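**Plan**
Retrosynthesis: (i) the C–C bond between the ring-bound ketone carbon and the central CH of the enolised 1,3-diketone (crossed Claisen with a vanillylidene acetone); (ii) the bond from the veratryl ring to its ring CH (anti-SN2' arylation); (iii) in one event, the bond between the acyl-bearing ring CH and the guaiacyl-bearing ring CH and the bond between the two olefinic ring carbons.
Enabling feature: in the cyclohexene, the guaiacyl CH, the ring CH2 and the adjacent olefinic CH map onto Cβ, Cα and C=O of coniferaldehyde. The acyl-bearing CH, the veratryl CH and the other olefinic CH map onto C-2, C-3 (held as a ketone) and C-4 of a 4-chloroacetoacetate, a 1,3-C,C-dinucleophile. One Michael/aldol/oxirane-closure event (Robinson-type [3+3]) joins the two three-carbon pieces; the olefinic carbons are joined first as the C–C bond of an oxirane.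
Forward: silylated coniferaldehyde + tert-butyl 4-chloroacetoacetate → carbocycle as an epoxy ketone → Wharton transposition → picolinate → arylcopper anti-SN2' (veratryl in, ring alkene in its final place) → acid → acylation of the enolate of silylated dehydrozingerone → desilylation.
Stereochemistry: the guaiacyl carbon comes from the diarylprolinol silyl ether catalyst; the oxirane (anti to the aryl group) from the chair aldol, and its C–O bond then sends the veratryl group to the opposite face; the acyl-bearing carbon is epimerisable and rests trans to both aryl groups.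

Key step: step 2

Remark: the sense of induction is taken from the usual shielding model of the E-iminium ion of a diarylprolinol silyl ether, which calls for the (R)-catalyst to give the (S)-configured guaiacyl carbon; the 1,3-diketone is drawn as the keto-enol tautomer of the target.

Step 1
Reactants: 1 coniferaldehyde, (E)-3-(4-hydroxy-3-methoxyphenyl)prop-2-enal
Product: 2 (E)-3-[3-methoxy-4-(triisopropylsilyloxy)phenyl]prop-2-enal
Conditions: TIPSCl, imidazole, DMF, rt
Reagents that add atoms: triisopropylsilyl chloride, CC(C)[Si](Cl)(C(C)C)C(C)C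
Why: Imidazole-promoted O-silylation of the phenol (silyl ether formation) should be clean, and the bulky silyl ether keeps the phenol from quenching the iminium ion and the bases of later steps; no stereocenter is formed.

Step 2
Reactants: 2 (E)-3-[3-methoxy-4-(triisopropylsilyloxy)phenyl]prop-2-enal; 3 tert-butyl 4-chloro-3-oxobutanoate
Product: 6 tert-butyl (1S,3R,4S,6S)-4-[3-methoxy-4-(triisopropylsilyloxy)phenyl]-2-oxo-7-oxabicyclo[4.1.0]heptane-3-carboxylate, via Michael adduct aldehyde 4 (not isolated), via chlorohydrin 5 (not isolated)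
Conditions: (R)-2-{bis[3,5-bis(trifluoromethyl)phenyl](trimethylsilyloxy)methyl}pyrrolidine (10 mol %), CH2Cl2, rt; then K2CO3, rt (one pot)
Reagents that add atoms: none
Why: The secondary amine condenses with enal 2 to an E-iminium ion whose β-carbon is attacked by the enol of the doubly activated C-2 of 3, which forges the bond between the ester-bearing carbon and the guaiacyl-bearing carbon and gives 4 after hydrolysis; K2CO3 then forms the α-chloro enolate at C-4, which closes the six-membered ring onto the aldehyde carbon (the bond between the two carbons that end as the ring CH=CH), and the alkoxide of 5 displaces chloride to give the oxirane. The closest known reaction type is the organocatalytic domino Michael/aldol/intramolecular SN2 sequence of γ-chloro-β-ketoesters with enals, a Robinson-type [3+3] annulation finished by a Darzens-type ring closure. The carbocycle closes by a 6-(enolexo)-exo-trig aldol addition and the oxirane by a 3-exo-tet substitution. The benzylic stereocenter is set by the catalyst, whose diarylsiloxymethyl group shields one face of the iminium ion; the two oxirane carbons follow from a chair transition state with the aryl group equatorial and from the need for a trans-diaxial chlorohydrin, which should place the oxygen anti to the aryl group; the ester-bearing carbon of the β-ketoester equilibrates to trans. The step needs 1,4- over 1,2-addition and attack through C-2 and not C-4, which iminium activation and the higher acidity of the 1,3-dicarbonyl CH2 secure, and only the chloromethyl carbon can reach the aldehyde through a six-membered ring.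

Step 3
Reactants: 6 tert-butyl (1S,3R,4S,6S)-4-[3-methoxy-4-(triisopropylsilyloxy)phenyl]-2-oxo-7-oxabicyclo[4.1.0]heptane-3-carboxylate
Product: 8 tert-butyl (1S,4S,6S)-4-hydroxy-6-[3-methoxy-4-(triisopropylsilyloxy)phenyl]cyclohex-2-ene-1-carboxylate, via epoxy hydrazone 7 (not isolated)
Conditions: N2H4·H2O, AcOH (cat.), MeOH, 0 °C to rt
Reagents that add atoms: none
Why: Wharton transposition: the hydrazone 7 opens the adjacent oxirane to an allylic diazene that loses N2, so the ketone carbon becomes an olefinic CH and the distal oxirane C–O bond, which is not broken, stays as the secondary alcohol anti to the aryl group, while the tert-butyl ester should retard pyrazolone formation.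

Step 4
Reactants: 8 tert-butyl (1S,4S,6S)-4-hydroxy-6-[3-methoxy-4-(triisopropylsilyloxy)phenyl]cyclohex-2-ene-1-carboxylate
Product: 9 tert-butyl (1S,4S,6S)-6-[3-methoxy-4-(triisopropylsilyloxy)phenyl]-4-(pyridine-2-carbonyloxy)cyclohex-2-ene-1-carboxylate
Conditions: picolinic acid, DCC, DMAP (cat.), CH2Cl2, rt
Reagents that add atoms: pyridine-2-carboxylic acid (picolinic acid), OC(=O)c1ccccn1
Why: Steglich esterification of the secondary allylic alcohol proceeds at oxygen with retention and installs the chelating picolinate leaving group needed for a γ-selective substitution.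

Step 5
Reactants: 9 tert-butyl (1S,4S,6S)-6-[3-methoxy-4-(triisopropylsilyloxy)phenyl]-4-(pyridine-2-carbonyloxy)cyclohex-2-ene-1-carboxylate; 10 3,4-dimethoxyphenylmagnesium bromide
Product: 11 tert-butyl (1R,2R,6S)-2-(3,4-dimethoxyphenyl)-6-[3-methoxy-4-(triisopropylsilyloxy)phenyl]cyclohex-3-ene-1-carboxylate
Conditions: CuBr·SMe2 (10 mol %), THF, −40 to 0 °C
Reagents that add atoms: none
Why: Copper-catalysed anti-SN2' allylic substitution: the arylcopper species adds to the alkene face opposite the magnesium-chelated picolinate and reductive elimination places the aryl group on the γ-carbon, so the new benzylic stereocenter is set cis to the guaiacyl group and trans to the ester by transfer of chirality from the C–O bond, while the double bond moves into its final position.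

Step 6
Reactants: 11 tert-butyl (1R,2R,6S)-2-(3,4-dimethoxyphenyl)-6-[3-methoxy-4-(triisopropylsilyloxy)phenyl]cyclohex-3-ene-1-carboxylate
Product: 12 (1R,2R,6S)-2-(3,4-dimethoxyphenyl)-6-[3-methoxy-4-(triisopropylsilyloxy)phenyl]cyclohex-3-ene-1-carboxylic acid
Conditions: CF3CO2H, anisole, CH2Cl2, 0 °C to rt
Reagents that add atoms: none
Why: Acidolysis of the tert-butyl ester (E1 loss of the tert-butyl cation, with anisole as scavenger) should free the acid without touching the aryl silyl ether, the ring alkene or the stereocenters.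

Step 7
Reactants: 13 dehydrozingerone, (E)-4-(4-hydroxy-3-methoxyphenyl)but-3-en-2-one
Product: 14 (E)-4-[3-methoxy-4-(triisopropylsilyloxy)phenyl]but-3-en-2-one
Conditions: TIPSCl, imidazole, DMF, rt
Reagents that add atoms: triisopropylsilyl chloride, CC(C)[Si](Cl)(C(C)C)C(C)C
Why: Imidazole-promoted O-silylation (silyl ether formation) masks the phenol so that only the methyl ketone is deprotonated in the next step; no stereocenter is formed.

Step 8
Reactants: 12 (1R,2R,6S)-2-(3,4-dimethoxyphenyl)-6-[3-methoxy-4-(triisopropylsilyloxy)phenyl]cyclohex-3-ene-1-carboxylic acid; 14 (E)-4-[3-methoxy-4-(triisopropylsilyloxy)phenyl]but-3-en-2-one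
Product: 17 (2Z,4E)-1-{(1R,2R,6S)-2-(3,4-dimethoxyphenyl)-6-[3-methoxy-4-(triisopropylsilyloxy)phenyl]cyclohex-3-en-1-yl}-3-hydroxy-5-[3-methoxy-4-(triisopropylsilyloxy)phenyl]penta-2,4-dien-1-one, via acyl imidazolide 15 (not isolated), via lithium enolate 16 (not isolated)
Conditions: 12, CDI, THF, rt; 14 (2.2 equiv), LiN(SiMe3)2 (2.2 equiv), THF, −78 °C; combine, −78 to 0 °C; aq. NH4Cl
Reagents that add atoms: none
Why: Crossed Claisen-type C-acylation: the kinetic cross-conjugated lithium enolate 16 of the methyl ketone attacks the acyl imidazolide 15 and the 1,3-diketone is drawn out of the equilibrium as its enolate, while the epimerisable carbon next to the new ketone can settle in the all-trans (all-equatorial) arrangement.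

Step 9
Reactants: 17 (2Z,4E)-1-{(1R,2R,6S)-2-(3,4-dimethoxyphenyl)-6-[3-methoxy-4-(triisopropylsilyloxy)phenyl]cyclohex-3-en-1-yl}-3-hydroxy-5-[3-methoxy-4-(triisopropylsilyloxy)phenyl]penta-2,4-dien-1-one
Product: 18 (2Z,4E)-1-[(1R,2R,6S)-2-(3,4-dimethoxyphenyl)-6-(4-hydroxy-3-methoxyphenyl)cyclohex-3-en-1-yl]-3-hydroxy-5-(4-hydroxy-3-methoxyphenyl)penta-2,4-dien-1-one (CNP0290899.1)
Conditions: Bu4NF, AcOH (1:1), THF, 0 °C
Reagents that add atoms: none
Why: Fluoride cleaves both aryl–O–Si bonds (desilylation) under acetic acid buffering, which should keep the base-sensitive keto-enol and the epimerisable ring carbon intact.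

**Compound list**
1 | coniferaldehyde, (E)-3-(4-hydroxy-3-methoxyphenyl)prop-2-enal | COc1cc(/C=C/C=O)ccc1O | starting material
2 | (E)-3-[3-methoxy-4-(triisopropylsilyloxy)phenyl]prop-2-enal | COc1cc(/C=C/C=O)ccc1O[Si](C(C)C)(C(C)C)C(C)C | intermediate
3 | tert-butyl 4-chloro-3-oxobutanoate | CC(C)(C)OC(=O)CC(=O)CCl | starting material
4 | tert-butyl 4-chloro-2-{(1S)-1-[3-methoxy-4-(triisopropylsilyloxy)phenyl]-3-oxopropyl}-3-oxobutanoate (Michael adduct, epimers at the ester-bearing carbon) | CC(C)(C)OC(=O)C(C(=O)CCl)[C@H](CC=O)c1ccc(O[Si](C(C)C)(C(C)C)C(C)C)c(OC)c1 | intermediate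
5 | tert-butyl (1R,3R,4S,6S)-3-chloro-4-hydroxy-6-[3-methoxy-4-(triisopropylsilyloxy)phenyl]-2-oxocyclohexane-1-carboxylate (chlorohydrin, Cl and OH trans-diaxial) | O=C1[C@H](C(=O)OC(C)(C)C)[C@@H](c2ccc(O[Si](C(C)C)(C(C)C)C(C)C)c(OC)c2)C[C@H](O)[C@H]1Cl | intermediate
6 | tert-butyl (1S,3R,4S,6S)-4-[3-methoxy-4-(triisopropylsilyloxy)phenyl]-2-oxo-7-oxabicyclo[4.1.0]heptane-3-carboxylate | O=C1[C@H](C(=O)OC(C)(C)C)[C@@H](c3ccc(O[Si](C(C)C)(C(C)C)C(C)C)c(OC)c3)C[C@@H]2O[C@@H]21 | intermediate
7 | hydrazone of 6, tert-butyl 2-hydrazinylidene-4-[3-methoxy-4-(triisopropylsilyloxy)phenyl]-7-oxabicyclo[4.1.0]heptane-3-carboxylate (ring stereocentres as in 6) | NN=C1[C@H](C(=O)OC(C)(C)C)[C@@H](c3ccc(O[Si](C(C)C)(C(C)C)C(C)C)c(OC)c3)C[C@@H]2O[C@@H]21 | intermediate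
8 | tert-butyl (1S,4S,6S)-4-hydroxy-6-[3-methoxy-4-(triisopropylsilyloxy)phenyl]cyclohex-2-ene-1-carboxylate | CC(C)(C)OC(=O)[C@H]1C=C[C@@H](O)C[C@@H]1c2ccc(O[Si](C(C)C)(C(C)C)C(C)C)c(OC)c2 | intermediate
9 | tert-butyl (1S,4S,6S)-6-[3-methoxy-4-(triisopropylsilyloxy)phenyl]-4-(pyridine-2-carbonyloxy)cyclohex-2-ene-1-carboxylate | CC(C)(C)OC(=O)[C@H]1C=C[C@@H](OC(=O)c2ccccn2)C[C@@H]1c3ccc(O[Si](C(C)C)(C(C)C)C(C)C)c(OC)c3 | intermediate
10 | 3,4-dimethoxyphenylmagnesium bromide (commercial THF solution) | COc1ccc([Mg]Br)cc1OC | starting material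
11 | tert-butyl (1R,2R,6S)-2-(3,4-dimethoxyphenyl)-6-[3-methoxy-4-(triisopropylsilyloxy)phenyl]cyclohex-3-ene-1-carboxylate | CC(C)(C)OC(=O)[C@H]1[C@H](c2ccc(OC)c(OC)c2)C=CC[C@@H]1c3ccc(O[Si](C(C)C)(C(C)C)C(C)C)c(OC)c3 | intermediate
12 | (1R,2R,6S)-2-(3,4-dimethoxyphenyl)-6-[3-methoxy-4-(triisopropylsilyloxy)phenyl]cyclohex-3-ene-1-carboxylic acid | OC(=O)[C@H]1[C@H](c2ccc(OC)c(OC)c2)C=CC[C@@H]1c3ccc(O[Si](C(C)C)(C(C)C)C(C)C)c(OC)c3 | intermediate
13 | dehydrozingerone, (E)-4-(4-hydroxy-3-methoxyphenyl)but-3-en-2-one | CC(=O)/C=C/c1ccc(O)c(OC)c1 | starting material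
14 | (E)-4-[3-methoxy-4-(triisopropylsilyloxy)phenyl]but-3-en-2-one | CC(=O)/C=C/c1ccc(O[Si](C(C)C)(C(C)C)C(C)C)c(OC)c1 | intermediate
15 | {(1R,2R,6S)-2-(3,4-dimethoxyphenyl)-6-[3-methoxy-4-(triisopropylsilyloxy)phenyl]cyclohex-3-en-1-yl}(1H-imidazol-1-yl)methanone | O=C(n4ccnc4)[C@H]1[C@H](c2ccc(OC)c(OC)c2)C=CC[C@@H]1c3ccc(O[Si](C(C)C)(C(C)C)C(C)C)c(OC)c3 | intermediate
16 | lithium (E)-4-[3-methoxy-4-(triisopropylsilyloxy)phenyl]buta-1,3-dien-2-olate | [Li]OC(=C)/C=C/c1ccc(O[Si](C(C)C)(C(C)C)C(C)C)c(OC)c1 | intermediate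
17 | (2Z,4E)-1-{(1R,2R,6S)-2-(3,4-dimethoxyphenyl)-6-[3-methoxy-4-(triisopropylsilyloxy)phenyl]cyclohex-3-en-1-yl}-3-hydroxy-5-[3-methoxy-4-(triisopropylsilyloxy)phenyl]penta-2,4-dien-1-one | COc1cc(/C=C/C(O)=C/C(=O)[C@@H]2[C@@H](c3ccc(O[Si](C(C)C)(C(C)C)C(C)C)c(OC)c3)CC=C[C@H]2c2ccc(OC)c(OC)c2)ccc1O[Si](C(C)C)(C(C)C)C(C)C | intermediate
18 | (2Z,4E)-1-[(1R,2R,6S)-2-(3,4-dimethoxyphenyl)-6-(4-hydroxy-3-methoxyphenyl)cyclohex-3-en-1-yl]-3-hydroxy-5-(4-hydroxy-3-methoxyphenyl)penta-2,4-dien-1-one (CNP0290899.1) | COc1cc(/C=C/C(O)=C/C(=O)[C@@H]2[C@@H](c3ccc(O)c(OC)c3)CC=C[C@H]2c2ccc(OC)c(OC)c2)ccc1O | target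

**Step count and risks**
Total step count: 9. Longest linear sequence: 8 steps (1, 2, 3, 4, 5, 6, 8, 9); step 7 is a one-step side branch.

Step 3 (Wharton transposition). What may go wrong: after hydrazone formation the second nitrogen may acylate on the neighbouring ester (pyrazolone ring closure), or the hydrazone may rest as the conjugated ene-hydrazine and not fragment. Fallback from 6: the ketone is reduced with NaBH4/CeCl3·7H2O (MeOH, −40 °C) to the epoxy alcohol F1, which is converted with 1,1'-thiocarbonyldiimidazole (DMAP, CH2Cl2) into the imidazole-1-carbothioate F2. Treatment of F2 with Bu3SnH/AIBN (toluene, 90 °C) generates the carbon radical next to the oxirane (Barton–McCombie-type deoxygenation), which opens the adjacent C–O bond; the alkoxy radical takes up hydrogen to give 8, where the route is rejoined.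

Step 5 (anti-SN2' arylation). What may go wrong: deprotonation of the CH between the ester and the alkene by the Grignard reagent followed by 1,4-elimination of the picolinate to a cyclohexadiene ester, or substitution at the carbinol carbon in place of the γ-carbon. Fallback from 8: oxidation with MnO2 (CH2Cl2) gives the enone F3. Conjugate addition of 10 with CuBr·SMe2 (THF, −78 °C) should occur trans to the ester, and the enolate is trapped with N-(5-chloropyridin-2-yl)-1,1,1-trifluoro-N-(trifluoromethylsulfonyl)methanesulfonamide as the regiodefined enol triflate F4. Reduction of the C–O bond of F4 with Pd(OAc)2/PPh3, HCO2H and Bu3N (DMF, 60 °C) gives 11, where the route is rejoined.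

Step 8 (crossed Claisen acylation). What may go wrong: proton transfer from the acidic CH next to the acyl imidazolide to the enolate, O-acylation in place of C-acylation, and slow attack at the hindered carbonyl group. Fallback from 12: MeLi (2.2 equiv, THF, −78 to 0 °C) converts the acid into the methyl ketone F5. Its kinetic enolate (LiN(iPr)2, THF, −78 °C) is added to aldehyde 2 to give the aldol F6, and oxidation of F6 with Dess–Martin periodinane gives 17, where the route is rejoined.

**Further compounds**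
F1 | step 3 | tert-butyl 2-hydroxy-4-[3-methoxy-4-(triisopropylsilyloxy)phenyl]-7-oxabicyclo[4.1.0]heptane-3-carboxylate (ring stereocentres as in 6, carbinol epimers) | OC1[C@H](C(=O)OC(C)(C)C)[C@@H](c3ccc(O[Si](C(C)C)(C(C)C)C(C)C)c(OC)c3)C[C@@H]2O[C@@H]21
F2 | step 3 | O-{3-(tert-butoxycarbonyl)-4-[3-methoxy-4-(triisopropylsilyloxy)phenyl]-7-oxabicyclo[4.1.0]heptan-2-yl} 1H-imidazole-1-carbothioate (ring stereocentres as in 6) | S=C(n4ccnc4)OC1[C@H](C(=O)OC(C)(C)C)[C@@H](c3ccc(O[Si](C(C)C)(C(C)C)C(C)C)c(OC)c3)C[C@@H]2O[C@@H]21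
F3 | step 5 | tert-butyl (1S,6S)-6-[3-methoxy-4-(triisopropylsilyloxy)phenyl]-4-oxocyclohex-2-ene-1-carboxylate | CC(C)(C)OC(=O)[C@H]1C=CC(=O)C[C@@H]1c2ccc(O[Si](C(C)C)(C(C)C)C(C)C)c(OC)c2
F4 | step 5 | tert-butyl (1R,2R,6S)-2-(3,4-dimethoxyphenyl)-6-[3-methoxy-4-(triisopropylsilyloxy)phenyl]-4-(trifluoromethylsulfonyloxy)cyclohex-3-ene-1-carboxylate | CC(C)(C)OC(=O)[C@H]1[C@H](c2ccc(OC)c(OC)c2)C=C(OS(=O)(=O)C(F)(F)F)C[C@@H]1c3ccc(O[Si](C(C)C)(C(C)C)C(C)C)c(OC)c3
F5 | step 8 | 1-{(1R,2R,6S)-2-(3,4-dimethoxyphenyl)-6-[3-methoxy-4-(triisopropylsilyloxy)phenyl]cyclohex-3-en-1-yl}ethan-1-one | CC(=O)[C@H]1[C@H](c2ccc(OC)c(OC)c2)C=CC[C@@H]1c3ccc(O[Si](C(C)C)(C(C)C)C(C)C)c(OC)c3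
F6 | step 8 | (E)-1-{(1R,2R,6S)-2-(3,4-dimethoxyphenyl)-6-[3-methoxy-4-(triisopropylsilyloxy)phenyl]cyclohex-3-en-1-yl}-3-hydroxy-5-[3-methoxy-4-(triisopropylsilyloxy)phenyl]pent-4-en-1-one (carbinol epimers) | O=C(CC(O)/C=C/c4ccc(O[Si](C(C)C)(C(C)C)C(C)C)c(OC)c4)[C@H]1[C@H](c2ccc(OC)c(OC)c2)C=CC[C@@H]1c3ccc(O[Si](C(C)C)(C(C)C)C(C)C)c(OC)c3
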